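## Structural features

The target (31) is an 18-membered macrocyclic bis(bibenzyl) made of four six-membered carbocycles: a 2-methoxy-1,4-benzoquinone (ring A), a para-phenylene (ring B), a 1,2,4-trisubstituted phenol (ring C) and a meta-phenylene (ring D). The rings are joined by two CH2CH2 bridges (A–B and C–D) and two diaryl ether oxygens (B–O–C and D–O–A). In ring A, C2 carries OMe, C3 is unsubstituted, C5 carries the oxygen to ring D and C6 the bridge to ring B; in ring C the free OH is ortho to the ether oxygen and para to the bridge. There is no stereocentre and no stereogenic double bond, so nothing of that kind has to be set or kept. The fragile parts are the methoxyquinone (a vinylogous ester, easily reduced and open to base and nucleophiles) and, towards oxidants, the ring C phenol; the quinone must therefore be unveiled last from an electron-rich, pentasubstituted arene. The real difficulty is closing the 18-membered ring together with the ether at the ring A oxygen, which is flanked by OMe and by the bridge and resists ordinary aryl–oxygen coupling. The key step exploits the 1,3-pattern of ring D: C1 bears the ring A oxygen and C3 the bridge from ring C, exactly the pattern of the 2-aryloxy-1,3-diene left by endo enyne metathesis of an ArO–C≡CH unit with a terminal alkene (C1 and C2 from the alkyne, C3 from the alkene, C6 as the new methylene), with C4 and C5 supplied later by a dienophile.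

## Logic of the disconnections

31 ⇒ 30. No skeletal bond is cut; the C1 and C4 carbonyls are traced back to a phenol and the methyl ether para to it. The quinone could not survive organolithium, ruthenium carbene, hot dienophile or alkoxide steps. Ring A becomes an ordinary arene; the forward oxidation must take the ring A 4-methoxyphenol and leave the less electron-rich ring C phenol.

30 ⇒ 29. The two O–CH2Ph bonds are cut. Benzyl withstands every basic, organometallic and thermal step and both groups fall in one hydrogenolysis. The demand is that nothing else reducible is left, which holds because ring D is aromatic by then.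

29 ⇒ 27 ⇒ 25 + 26. Ring D is cut at C3–C4 and C5–C6 after two C–S bonds are restored at C4 and C5. These two carbons carry no substituent, so they can come from the acetylene equivalent 26. Ring D shrinks to a diene inside the macrocycle; the diene must be E and able to reach s-cis, and base must expel sulfinate twice rather than the aryloxide.

25 ⇒ 23. The C2=C3 and C1=C6 double bonds are cut; C2–C3 is the ring-closing bond. The macrocycle opens to an acyclic enyne and the hindered ether at ring A is reduced to an O–C(sp) bond. The forward step needs endo closure, an E alkene and dilution.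

23 ⇒ 20 ⇒ 17 + 18. The triple bond is traced to a dichlorovinyl group and the O–C bond to addition of the phenoxide of 17 to 18. The hindered oxygen attacks a small two-carbon electrophile, so no aryl–O coupling is needed. Because 23 is labile it is made immediately before use, and the n-BuLi step must spare the benzyl ethers.

17 ⇒ 14. C–O is exchanged for C–Br. The bromine of 1 serves as a latent oxygen through steps 2–8, which saves a protecting group. Bromine–lithium exchange must outrun deprotonation of the benzyl ethers.

14 ⇒ 7 + 12. The bond between the ring B carbon and the bridge CH2 is cut. An sp2–sp3 coupling gives the saturated bridge directly, so no stilbene has to be hydrogenated beside the butenyl group and the benzyl ethers; a ring B nitrile or a Wittig link was rejected for that reason. The two fragments are of similar size. All B–H must be gone before 12 is added, and palladium must choose the iodide of 12 over the hindered bromide of 13.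

7 ⇒ 6 ⇒ 4 ⇒ 3 ⇒ 1. The vinyl group comes from an aldehyde, the formyl C–C bond from lithiation between Br and OBn, the benzyl ether from a phenol, and the aryl C–O bond from aryl–CHO by oxidative rearrangement. 1 already carries both methoxy groups and distinguishes the two future oxygens as CHO and Br. Lithiation must occur between Br and OBn, not between the methoxy groups, and without Br/Li exchange.

12 ⇒ 11 ⇒ 10 ⇒ 8 + 9. The benzylic C–H is traced to C–OH, the chain C–C bond to allylmagnesium bromide addition, and the B–O–C ether to copper-mediated arylation. 8 has the oxygen pattern of ring C with one free phenol; 9 brings ring B with the iodide for step 8. The etherification must leave C–I intact, and the deoxygenation must not move the double bond.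

## Other disconnections considered

Alternative 1: The cut lies in ring A, at the C1–C2 bond (and the C3–H bond), so ring A derives from a cyclobutenone and a methoxy-substituted alkyne unit. Forward, the macrocyclic 4-hydroxy-4-(methoxyethynyl)cyclobutenone A2, which is the adduct of an alkynyl-lithium reagent with the ketone-like carbonyl of the macrocyclic cyclobutenedione A3, would be heated. Electrocyclic opening gives an enynylketene that closes between the ketene carbon and the distal alkyne carbon to a diradical, which is quenched by hydrogen transfer from the hydroxyl group to give A1, the ring C benzyl ether of the target.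
- In favour: the substitution pattern of the quinone follows from the connectivity of A2 and cannot be scrambled.
- Better than the chosen plan: the quinone arrives at its final oxidation level without an oxidant, so the chemoselectivity question of step 16 does not arise.
- Equal: the ring A–O–ring D ether would come from addition–elimination on the four-membered ring, as undemanding as step 10.
- Against: an oxygen substituent on the alkyne terminus stabilises the radical of the competing five-membered closure, so diversion away from the quinone is expected; A2 joins a tertiary propargylic alcohol to an acid-labile ynol ether; the rearrangement closes ring A but not the macrocycle, so A3 needs a macrocyclisation of its own; A1 must still lose its benzyl group beside the quinone, which by hydrogenolysis means reduction and re-oxidation.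
- Comparison: structurally the key step is spent on ring A, whereas the chosen plan builds ring D and the macrocycle at once. Mechanistically a reagent-free thermal cascade stands against a catalytic carbene process that needs dilution. Step economy is about level, because what is saved at the end is spent on A3.

Alternative 2: The cut is the ether bond between the ring B oxygen and C1 of ring C. Forward, the open-chain bisphenol A5 (3,5-dichloro-4-hydroxyphenyl ring B, 3,5-dibromo-4-hydroxyphenyl ring C) would be treated with Tl(NO3)3 (trivalent thallium). The dibromophenol is oxidised, the ring B oxygen adds at a bromine-bearing ortho carbon, and zinc removes that bromine and rearomatises ring C to give A4.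
- In favour: it is the biogenetic bond construction and closes the ring at the unhindered ether.
- Better than the chosen plan: the free ring C hydroxyl ortho to the new ether comes straight from the mechanism, with no protecting group on either phenol.
- Equal: A5 is assembled from two simple phenethyl units, comparable in effort to 23.
- Against: a stoichiometric, highly toxic thallium salt; three halogens to install and then remove by hydrogenolysis, which like the zinc step reduces the quinone and forces a re-oxidation; the oxidant must tell the two halophenols apart; oxidative phenol coupling is sensitive to conformation in a ring of this size; the hindered ring A–O–ring D ether must still be made earlier by ordinary aryl ether coupling on a pentasubstituted ring, which the chosen plan avoids.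
- Comparison: structurally both plans close the macrocycle in the key step, here at ring C and in the chosen plan at ring D. Mechanistically a two-electron phenol oxidation with a stoichiometric heavy metal stands against catalytic metathesis. In step economy the halogenation and dehalogenation make it longer, although its key step needs no later ring construction.

Alternative 3: The cut is the bond between C6 of ring A and the adjacent bridge carbon, at the ketone oxidation level. Forward, the 20-membered macrolactone A7 (the ring A C1 oxygen esterified by the arylacetic acid of ring B) is irradiated at 254 nm. Homolysis of the O–acyl bond gives a caged radical pair that recombines at C6 and contracts the ring by two atoms to the ortho-hydroxyaryl benzyl ketone A6.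
- Better than the chosen plan: the large ring is first closed by ester formation, a more dependable closure than the metathesis of step 12.
- Equal: the migration terminus is unambiguous, because the other ortho position and the para position of that oxygen carry methoxy groups.
- Better: the rearrangement frees exactly the phenol needed for the quinone, so that oxygen needs no protecting group.
- Better: after the key step only ketone reduction, debenzylation and oxidation remain, one operation fewer than in the chosen plan.
- Against: arylacetyl radicals lose CO quickly, which opens paths to decarbonylated recombination and simple ester cleavage; diaryl ethers and the electron-rich rings absorb at 254 nm and can rearrange; the di-ortho-substituted ketone must then be reduced to CH2; as in Alternative 2, the ring A–O–ring D ether has to be made beforehand at the hindered oxygen.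
- Comparison: structurally a bridge C–C bond is formed at ring A instead of building ring D. Mechanistically radical-pair photochemistry with little control stands against a reversible, thermodynamically steered catalytic process. Step economy is roughly equal overall, since the saving after the key step is offset by the separate synthesis of the ring D ether.

Key step: step 12

Remark on the chemistry: 23 and 25 are isomers (C42H40O6), the ring in 25, 29 and 31 has 18 members, and 11, 27 and 28 are racemic or diastereomeric mixtures whose stereocentres are erased in the following step.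

## Route

Step 1
Reactants: 1 5-bromo-2,4-dimethoxybenzaldehyde
Product: 3 5-bromo-2,4-dimethoxyphenol, via aryl formate 2 (not isolated)
Conditions: mCPBA, CH2Cl2, 0→25 °C; then K2CO3 (cat.), MeOH, 25 °C
Reagents that add atoms: meta-chloroperbenzoic acid (mCPBA), OOC(=O)c1cccc(Cl)c1
Why: Baeyer–Villiger oxidation (Dakin-type): the electron-rich aryl group migrates to oxygen and the formate is cleaved by methanolysis.

Step 2
Reactants: 3 5-bromo-2,4-dimethoxyphenol
Product: 4 1-(benzyloxy)-5-bromo-2,4-dimethoxybenzene
Conditions: BnBr, K2CO3, DMF, 25 °C
Reagents that add atoms: benzyl bromide, BrCc1ccccc1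
Why: Williamson ether synthesis on an unhindered phenoxide.

Step 3
Reactants: 4 1-(benzyloxy)-5-bromo-2,4-dimethoxybenzene
Product: 6 2-(benzyloxy)-6-bromo-3,5-dimethoxybenzaldehyde, via aryllithium 5 (not isolated)
Conditions: LiN(iPr)2, THF, −78 °C; DMF, −78→0 °C; H2O
Reagents that add atoms: N,N-dimethylformamide, CN(C)C=O
Why: Directed ortho-lithiation: the C–H flanked by Br and OBn is acidified by both, the amide base deprotonates it without Br/Li exchange, and at −78 °C the ortho-bromoaryllithium should not lose LiBr; DMF then formylates it.

Step 4
Reactants: 6 2-(benzyloxy)-6-bromo-3,5-dimethoxybenzaldehyde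
Product: 7 2-(benzyloxy)-4-bromo-3-ethenyl-1,5-dimethoxybenzene
Conditions: Ph3PCH3Br, KOtBu, THF, 0→25 °C
Reagents that add atoms: methyltriphenylphosphonium bromide, C[P+](c1ccccc1)(c1ccccc1)c1ccccc1.[Br-]
Why: Wittig methylenation; the small ylide should reach the di-ortho-substituted aldehyde without difficulty.

Step 5
Reactants: 8 4-(benzyloxy)-3-hydroxybenzaldehyde; 9 (4-iodophenyl)boronic acid
Product: 10 4-(benzyloxy)-3-(4-iodophenoxy)benzaldehyde
Conditions: Cu(OAc)2, pyridine, 4 Å MS, CH2Cl2, air, 25 °C
Reagents that add atoms: none
Why: Chan–Lam–Evans aryl ether synthesis: divalent copper couples phenol and arylboronic acid at room temperature under air, where the C–I bond and the aldehyde are not touched.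

Step 6
Reactants: 10 4-(benzyloxy)-3-(4-iodophenoxy)benzaldehyde
Product: 11 rac-1-[4-(benzyloxy)-3-(4-iodophenoxy)phenyl]but-3-en-1-ol
Conditions: CH2=CHCH2MgBr, THF, −78 °C; H2O
Reagents that add atoms: allylmagnesium bromide, C=CC[Mg]Br
Why: Grignard addition to the aldehyde; the allyl reagent does not exchange with the aryl iodide at −78 °C, and the new carbinol stereocentre is formed without control (racemate) and removed in step 7.

Step 7
Reactants: 11 rac-1-[4-(benzyloxy)-3-(4-iodophenoxy)phenyl]but-3-en-1-ol
Product: 12 1-(benzyloxy)-4-(but-3-en-1-yl)-2-(4-iodophenoxy)benzene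
Conditions: Et3SiH, CF3CO2H, CH2Cl2, −20→0 °C
Reagents that add atoms: none
Why: Ionic hydrogenation: the acid ionises the benzylic alcohol to a cation stabilised by the para-benzyloxy group and the silane delivers hydride; the monosubstituted alkene and the C–I bond are inert under these conditions.

Step 8
Reactants: 7 2-(benzyloxy)-4-bromo-3-ethenyl-1,5-dimethoxybenzene; 12 1-(benzyloxy)-4-(but-3-en-1-yl)-2-(4-iodophenoxy)benzene
Product: 14 ring A bromide of the A–B–C bibenzyl diaryl ether, via alkylborane 13 (not isolated)
Conditions: 7, 9-BBN, THF, 0→25 °C; then aq. K3PO4, 12, Pd(dppf)Cl2 (5 mol %), DMF, 25→45 °C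
Reagents that add atoms: none
Why: Hydroboration/B-alkyl Suzuki–Miyaura coupling: 9-BBN adds to the styrene terminus, residual B–H is destroyed by the aqueous base before the alkene-bearing 12 is added, and zerovalent palladium should insert into the unhindered C–I bond far faster than into the di-ortho-substituted, electron-rich C–Br bond.

Step 9
Reactants: 14 ring A bromide of the A–B–C bibenzyl diaryl ether
Product: 17 ring A phenol of the A–B–C bibenzyl diaryl ether, via aryllithium 15 (not isolated), via dimethyl boronate 16 (not isolated)
Conditions: n-BuLi, THF, −78 °C; B(OMe)3, −78→0 °C; then 30% H2O2, 0→25 °C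
Reagents that add atoms: hydrogen peroxide, OO
Why: Bromine–lithium exchange (faster at −78 °C than deprotonation of the benzyl ethers), borylation and oxidative 1,2-migration to oxygen; the unactivated terminal alkene does not react with basic H2O2.

Step 10
Reactants: 17 ring A phenol of the A–B–C bibenzyl diaryl ether; 18 trichloroethene
Product: 20 aryl (E)-1,2-dichlorovinyl ether of 17, via dichloroethyne 19 (not isolated)
Conditions: K2CO3, DMF, 70 °C
Reagents that add atoms: none
Why: Base converts 18 into dichloroethyne in situ and the phenoxide adds to it in anti fashion, the established route to aryl (E)-1,2-dichlorovinyl ethers; the hindered oxygen only has to attack a small linear electrophile.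

Step 11
Reactants: 20 aryl (E)-1,2-dichlorovinyl ether of 17
Product: 23 aryl ethynyl ether with the but-3-enyl group on ring C, via chloroethynyl ether 21 (not isolated), via lithium acetylide 22 (not isolated)
Conditions: n-BuLi (2.3 equiv), THF, −78→−40 °C; MeOH, −78 °C; used at once
Reagents that add atoms: none
Why: Dehydrochlorination to the chloroalkyne, Cl/Li exchange and protonation (standard ynol ether synthesis from dichlorovinyl ethers); vinylic deprotonation at −78 °C should outpace attack on the benzyl ethers, and 23 is not stored because aryl ethynyl ethers hydrate and oligomerise readily.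

Step 12
Reactants: 23 aryl ethynyl ether with the but-3-enyl group on ring C
Product: 25 18-membered (E)-2-aryloxy-1,3-diene macrocycle (dibenzyl ether), via aryloxybutadiene 24 (not isolated)
Conditions: (H2IMes)(PCy3)Cl2Ru=CHPh (second-generation Grubbs catalyst, 10 mol %), ethene (1 atm), toluene (1 mM), 25 °C; then argon purge, 70 °C
Reagents that add atoms: ethene, C=C
Why: Ring-closing enyne metathesis of an alkynyl ether, run as its ethene-mediated tandem variant: the ruthenium methylidene adds across the C≡C bond of 23 to a ruthenacyclobutene that opens to a vinylcarbene, and ethene turns this over to the 2-aryloxybuta-1,3-diene 24. After the ethene is purged, the alkylidene formed at the butenyl terminus undergoes ring-closing metathesis with the monosubstituted vinyl group of 24 and releases ethene to give 25; direct endo attack of the butenyl-derived alkylidene on the alkyne leads to the same diene. The closest known reaction types are endo-selective macrocyclic enyne ring-closing metathesis under ethene and enyne metathesis of alkynyl ethers. The 18-membered ring closes in the endo mode, with both alkyne carbons (future C1 and C2 of ring D) inside the ring and the new methylene (future C6) outside it. No stereocentre is formed; the only stereo-element is the C2=C3 double bond, whose E geometry is expected from thermodynamic control through reversible metathesis and the lower strain of the E isomer in the large ring. The step needs closure over oligomerisation (millimolar dilution, and the bimolecular alkyne step is done with ethene first), endo over exo closure (exo would place a trisubstituted enol-ether alkene in a 17-membered ring and is shut off once the alkyne has become 24), and reaction at the vinyl group rather than the 1,1-disubstituted oxygen-bearing alkene of 24 (which is sterically and electronically deactivated). Benzyl ethers, methyl ethers and the diaryl ether are inert to the catalyst.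

Step 13
Reactants: 25 18-membered (E)-2-aryloxy-1,3-diene macrocycle (dibenzyl ether); 26 (E)-1,2-bis(phenylsulfonyl)ethene
Product: 27 Diels–Alder adduct with ring D as a 4,5-trans-bis(phenylsulfonyl)cyclohexene (racemic mixture of C3 epimers)
Conditions: toluene, 90 °C
Reagents that add atoms: none
Why: Diels–Alder reaction of an electron-rich 2-aryloxydiene with a doubly activated acetylene equivalent; the E diene can reach s-cis with O and CH2 diverging as in the final meta-phenylene, the sulfonyl groups stay trans (suprafacial addition), C3 is uncontrolled, and all three new stereocentres are removed in step 14.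

Step 14
Reactants: 27 Diels–Alder adduct with ring D as a 4,5-trans-bis(phenylsulfonyl)cyclohexene
Product: 29 dibenzyl ether macrocycle with aromatic ring D, via monosulfone 28 (not isolated)
Conditions: KOtBu, THF, 0→25 °C
Reagents that add atoms: none
Why: Twofold base-induced elimination of benzenesulfinate (E1cB, then allylic isomerisation of the vinyl sulfone and a second β-elimination) driven by aromatisation; sulfinate is a far better leaving group than the aryloxide at C1, so the ether should stay.

Step 15
Reactants: 29 dibenzyl ether macrocycle with aromatic ring D
Product: 30 macrocyclic bisphenol (ring A as 4-methoxyphenol)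
Conditions: H2 (1 atm), Pd/C, EtOAc/MeOH, 25 °C
Reagents that add atoms: none
Why: Hydrogenolysis of both benzyl ethers over palladium on carbon; diaryl ethers, methyl ethers and the arenes are stable and no alkene remains.

Step 16
Reactants: 30 macrocyclic bisphenol (ring A as 4-methoxyphenol)
Product: 31 target quinone macrocycle CNP0332646.0
Conditions: PhI(OAc)2 (1.05 equiv), MeCN/H2O, 0 °C
Reagents that add atoms: water, O
Why: PhI(OAc)2 (trivalent iodine) oxidises the ring A 4-methoxyphenol through an aryloxy-iodane to the para-oxocarbenium ion, water adds at C4 and methanol is lost to give the quinone; the much less electron-rich ring C phenol is expected to react far more slowly, hence one equivalent at 0 °C.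

## Compound list

1 | 5-bromo-2,4-dimethoxybenzaldehyde | COc1cc(OC)c(Br)cc1C=O | starting material
2 | 5-bromo-2,4-dimethoxyphenyl formate | COc1cc(OC)c(Br)cc1OC=O | intermediate
3 | 5-bromo-2,4-dimethoxyphenol | COc1cc(OC)c(Br)cc1O | intermediate
4 | 1-(benzyloxy)-5-bromo-2,4-dimethoxybenzene | COc1cc(OC)c(Br)cc1OCc1ccccc1 | intermediate
5 | [2-(benzyloxy)-6-bromo-3,5-dimethoxyphenyl]lithium | [Li]c1c(Br)c(OC)cc(OC)c1OCc1ccccc1 | intermediate
6 | 2-(benzyloxy)-6-bromo-3,5-dimethoxybenzaldehyde | O=Cc1c(Br)c(OC)cc(OC)c1OCc1ccccc1 | intermediate
7 | 2-(benzyloxy)-4-bromo-3-ethenyl-1,5-dimethoxybenzene | C=Cc1c(Br)c(OC)cc(OC)c1OCc1ccccc1 | intermediate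
8 | 4-(benzyloxy)-3-hydroxybenzaldehyde | O=Cc1ccc(OCc2ccccc2)c(O)c1 | starting material
9 | (4-iodophenyl)boronic acid | OB(O)c1ccc(I)cc1 | starting material
10 | 4-(benzyloxy)-3-(4-iodophenoxy)benzaldehyde | O=Cc1ccc(OCc2ccccc2)c(Oc2ccc(I)cc2)c1 | intermediate
11 | rac-1-[4-(benzyloxy)-3-(4-iodophenoxy)phenyl]but-3-en-1-ol (racemate) | C=CCC(O)c1ccc(OCc2ccccc2)c(Oc2ccc(I)cc2)c1 | intermediate
12 | 1-(benzyloxy)-4-(but-3-en-1-yl)-2-(4-iodophenoxy)benzene | C=CCCc1ccc(OCc2ccccc2)c(Oc2ccc(I)cc2)c1 | intermediate
13 | 9-{2-[2-(benzyloxy)-6-bromo-3,5-dimethoxyphenyl]ethyl}-9-borabicyclo[3.3.1]nonane | COc1cc(OC)c(Br)c(CCB2C3CCCC2CCC3)c1OCc1ccccc1 | intermediate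
14 | 2-(benzyloxy)-3-[2-(4-{2-(benzyloxy)-5-(but-3-en-1-yl)phenoxy}phenyl)ethyl]-4-bromo-1,5-dimethoxybenzene | Brc1c(OC)cc(OC)c(OCc2ccccc2)c1CCc1ccc(cc1)Oc1cc(CCC=C)ccc1OCc1ccccc1 | intermediate
15 | aryllithium from 14 (Li in place of Br) | [Li]c1c(OC)cc(OC)c(OCc2ccccc2)c1CCc1ccc(cc1)Oc1cc(CCC=C)ccc1OCc1ccccc1 | intermediate
16 | dimethyl arylboronate from 15 (B(OMe)2 in place of Li) | COB(OC)c1c(OC)cc(OC)c(OCc2ccccc2)c1CCc1ccc(cc1)Oc1cc(CCC=C)ccc1OCc1ccccc1 | intermediate
17 | 3-(benzyloxy)-2-[2-(4-{2-(benzyloxy)-5-(but-3-en-1-yl)phenoxy}phenyl)ethyl]-4,6-dimethoxyphenol | Oc1c(OC)cc(OC)c(OCc2ccccc2)c1CCc1ccc(cc1)Oc1cc(CCC=C)ccc1OCc1ccccc1 | intermediate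
18 | trichloroethene | ClC=C(Cl)Cl | starting material
19 | dichloroethyne | ClC#CCl | intermediate
20 | 2-(benzyloxy)-3-[2-(4-{2-(benzyloxy)-5-(but-3-en-1-yl)phenoxy}phenyl)ethyl]-4-{[(E)-1,2-dichloroethenyl]oxy}-1,5-dimethoxybenzene | Cl/C=C(/Cl)Oc1c(OC)cc(OC)c(OCc2ccccc2)c1CCc1ccc(cc1)Oc1cc(CCC=C)ccc1OCc1ccccc1 | intermediate
21 | chloroethynyl ether from 20 (ArO–C≡C–Cl) | ClC#COc1c(OC)cc(OC)c(OCc2ccccc2)c1CCc1ccc(cc1)Oc1cc(CCC=C)ccc1OCc1ccccc1 | intermediate
22 | lithium acetylide from 21 (ArO–C≡C–Li) | [Li]C#COc1c(OC)cc(OC)c(OCc2ccccc2)c1CCc1ccc(cc1)Oc1cc(CCC=C)ccc1OCc1ccccc1 | intermediate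
23 | 2-(benzyloxy)-3-[2-(4-{2-(benzyloxy)-5-(but-3-en-1-yl)phenoxy}phenyl)ethyl]-4-(ethynyloxy)-1,5-dimethoxybenzene | C#COc1c(OC)cc(OC)c(OCc2ccccc2)c1CCc1ccc(cc1)Oc1cc(CCC=C)ccc1OCc1ccccc1 | intermediate
24 | 2-(benzyloxy)-3-[2-(4-{2-(benzyloxy)-5-(but-3-en-1-yl)phenoxy}phenyl)ethyl]-4-(buta-1,3-dien-2-yloxy)-1,5-dimethoxybenzene | C=CC(=C)Oc1c(OC)cc(OC)c(OCc2ccccc2)c1CCc1ccc(cc1)Oc1cc(CCC=C)ccc1OCc1ccccc1 | intermediate
25 | 18-membered macrocycle: ring A–O–C(=CH2)–CH=CH–CH2CH2–ring C, E alkene, benzyl ethers on rings A and C | COc1cc(OC)c2c(c1OCc1ccccc1)CCc1ccc(cc1)Oc1cc(ccc1OCc1ccccc1)CC/C=C/C(=C)O2 | intermediate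
26 | (E)-1,2-bis(phenylsulfonyl)ethene | O=S(=O)(/C=C/S(=O)(=O)c1ccccc1)c1ccccc1 | starting material
27 | cycloadduct of 25 and 26: ring D as 1-aryloxy-4,5-trans-bis(phenylsulfonyl)cyclohex-1-ene, racemic, mixture of C3 epimers | COc1cc(OC)c2c(c1OCc1ccccc1)CCc1ccc(cc1)Oc1cc(ccc1OCc1ccccc1)CCC1C=C(O2)CC(S(=O)(=O)c3ccccc3)C1S(=O)(=O)c1ccccc1 | intermediate
28 | monosulfone after the first elimination: ring D as 1-aryloxy-5-(phenylsulfonyl)cyclohexa-1,4-diene, racemic at C3 (one regioisomer drawn) | COc1cc(OC)c2c(c1OCc1ccccc1)CCc1ccc(cc1)Oc1cc(ccc1OCc1ccccc1)CCC1C=C(O2)CC(S(=O)(=O)c3ccccc3)=C1 | intermediate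
29 | macrocycle with aromatic ring D, benzyl ethers on rings A and C | COc1cc(OC)c2c(c1OCc1ccccc1)CCc1ccc(cc1)Oc1cc(ccc1OCc1ccccc1)CCc1cccc(c1)O2 | intermediate
30 | macrocyclic bisphenol (ring A 2,4-dimethoxy-phenol type, ring C phenol) | COc1cc(OC)c2c(c1O)CCc1ccc(cc1)Oc1cc(ccc1O)CCc1cccc(c1)O2 | intermediate
31 | CNP0332646.0, macrocyclic 2-methoxy-1,4-benzoquinone (no stereocentre) | COC1=CC(=O)C2=C(CCc3ccc(cc3)Oc3cc(ccc3O)CCc3cccc(c3)O2)C1=O | target

## Step count and least certain steps

Total: 16 steps. Longest linear sequence: 13 steps (1 to 31 through steps 1–4 and 8–16); the branch from 8 and 9 contributes steps 5–7.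

Step 12 (key step). The most likely failures are cross-metathesis oligomerisation outcompeting ring closure, and arrest of the catalyst as an oxygen-stabilised carbene at the aryloxy-bearing carbon; acid-induced erosion of the ynol ether before it is consumed is a further risk. Fallback, setting out from 17 and returning at 25: 17 is acylated with acryloyl chloride (Et3N, CH2Cl2, 0 °C) to the aryl acrylate F1. Ring-closing metathesis of the acrylate with the butenyl group (second-generation Grubbs catalyst, toluene, 1 mM, 80 °C), a plain ene–ene macrocyclisation of the kind used for macrocyclic enoates, should give the 18-membered aryl (E)-enoate F2. Carbonyl methylenation of this aryl ester with Cp2Ti(μ-CH2)(μ-Cl)AlMe2 (Tebbe reagent; pyridine, THF, −40→0 °C) converts C=O into C=CH2 and gives 25, which continues with step 13. This path also dispenses with 20 and 23.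

Step 11. The likely failure is loss of the terminal ynol ether during quench and isolation through hydration or oligomerisation; partial metalation of the benzyl ethers by excess n-BuLi is the second risk. Fallback, setting out from 20 and returning at 23: the lithium acetylide 22 is quenched with Me3SiCl instead of methanol to give the C-silylated ynol ether F3, which can be purified and stored. The silyl group is removed with Bu4NF (THF, −78 °C) immediately before step 12, so that 23 is never concentrated or kept.

Step 14. The likely failure is stalling after the first elimination, or conjugate addition of tert-butoxide to the vinyl sulfone instead of the isomerisation needed for the second elimination. Fallback, setting out from 27 and returning at 29: reductive elimination of both sulfonyl groups with sodium amalgam (Na(Hg), Na2HPO4, MeOH/THF, −20 °C), the classical unmasking of this acetylene equivalent, gives the 1-aryloxycyclohexa-1,4-diene F4. Dehydrogenation with DDQ (1 equiv, CH2Cl2, 0 °C) then aromatises ring D to 29.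

Step 16. The likely failure is over-oxidation, that is, competing attack of the oxidant on the ring C phenol. Fallback, setting out from 30 and returning at 31: the ring C phenol has only one ortho substituent and should be silylated in preference to the di-ortho-substituted ring A phenol (TBSCl 1 equiv, imidazole, DMF, 0 °C), giving the mono-silyl ether F5. PhI(OAc)2 then oxidises the only free phenol to the quinone silyl ether F6, and HF·pyridine (THF, 0 °C) removes the silyl group to give 31.

Step 7. The likely failure is β-proton loss from the benzylic cation followed by re-protonation and reduction with migration of the double bond, or alkylation of an arene by the cation. Fallback, setting out from 10 and returning at 12: NaBH4 (MeOH, 0 °C) reduces 10 to the benzylic alcohol F7, PBr3 (Et2O, 0 °C) gives the benzylic bromide F8, and SN2 coupling with allylmagnesium bromide (THF, 0 °C) gives 12 without a cationic intermediate.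

## Further compounds

F1 | step 12 | 3-(benzyloxy)-2-[2-(4-{2-(benzyloxy)-5-(but-3-en-1-yl)phenoxy}phenyl)ethyl]-4,6-dimethoxyphenyl prop-2-enoate | C=CC(=O)Oc1c(OC)cc(OC)c(OCc2ccccc2)c1CCc1ccc(cc1)Oc1cc(CCC=C)ccc1OCc1ccccc1
F2 | step 12 | 18-membered macrocyclic aryl (E)-enoate: ring A–O–C(=O)–CH=CH–CH2CH2–ring C, benzyl ethers on rings A and C | COc1cc(OC)c2c(c1OCc1ccccc1)CCc1ccc(cc1)Oc1cc(ccc1OCc1ccccc1)CC/C=C/C(=O)O2
F3 | step 11 | C-trimethylsilyl derivative of 23 (ArO–C≡C–SiMe3) | C[Si](C)(C)C#COc1c(OC)cc(OC)c(OCc2ccccc2)c1CCc1ccc(cc1)Oc1cc(CCC=C)ccc1OCc1ccccc1
F4 | step 14 | macrocycle with ring D as 1-aryloxycyclohexa-1,4-diene, racemic at C3, benzyl ethers on rings A and C | COc1cc(OC)c2c(c1OCc1ccccc1)CCc1ccc(cc1)Oc1cc(ccc1OCc1ccccc1)CCC1C=C(O2)CC=C1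
F5 | step 16 | ring C tert-butyldimethylsilyl ether of 30 | COc1cc(OC)c2c(c1O)CCc1ccc(cc1)Oc1cc(ccc1O[Si](C)(C)C(C)(C)C)CCc1cccc(c1)O2
F6 | step 16 | ring C tert-butyldimethylsilyl ether of 31 | COC1=CC(=O)C2=C(CCc3ccc(cc3)Oc3cc(ccc3O[Si](C)(C)C(C)(C)C)CCc3cccc(c3)O2)C1=O
F7 | step 7 | [4-(benzyloxy)-3-(4-iodophenoxy)phenyl]methanol | OCc1ccc(OCc2ccccc2)c(Oc2ccc(I)cc2)c1
F8 | step 7 | 1-(benzyloxy)-4-(bromomethyl)-2-(4-iodophenoxy)benzene | BrCc1ccc(OCc2ccccc2)c(Oc2ccc(I)cc2)c1
A1 | alternative 1 | ring C benzyl ether of the target quinone macrocycle | COC1=CC(=O)C2=C(CCc3ccc(cc3)Oc3cc(ccc3OCc3ccccc3)CCc3cccc(c3)O2)C1=O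
A2 | alternative 1 | macrocyclic 2-alkyl-3-aryloxy-4-hydroxy-4-(methoxyethynyl)cyclobut-2-enone, racemic carbinol | COC#CC1(O)C(=O)C2=C1Oc1cccc(c1)CCc1ccc(OCc3ccccc3)c(c1)Oc1ccc(CC2)cc1
A3 | alternative 1 | macrocyclic 3-aryloxy-4-alkylcyclobut-3-ene-1,2-dione | O=C1C(=O)C2=C1Oc1cccc(c1)CCc1ccc(OCc3ccccc3)c(c1)Oc1ccc(CC2)cc1
A4 | alternative 2 | target macrocycle with two chlorines on ring B and one bromine on ring C | COC1=CC(=O)C2=C(CCc3cc(Cl)c(c(Cl)c3)Oc3cc(cc(Br)c3O)CCc3cccc(c3)O2)C1=O
A5 | alternative 2 | open-chain quinone bisphenol with 3,5-dichloro-4-hydroxyphenethyl (ring B) and 3,5-dibromo-4-hydroxyphenethyl (ring C) groups | COC1=CC(=O)C(Oc2cccc(CCc3cc(Br)c(O)c(Br)c3)c2)=C(CCc2cc(Cl)c(O)c(Cl)c2)C1=O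
A6 | alternative 3 | 18-membered ortho-hydroxyaryl benzyl ketone macrocycle, ring C benzyl ether | COc1cc(OC)c2c(c1O)C(=O)Cc1ccc(cc1)Oc1cc(ccc1OCc1ccccc1)CCc1cccc(c1)O2
A7 | alternative 3 | 20-membered macrolactone: aryl ester of the ring A oxygen with the ring B arylacetic acid, ring C benzyl ether | COc1cc(OC)c2cc1OC(=O)Cc1ccc(cc1)Oc1cc(ccc1OCc1ccccc1)CCc1cccc(c1)O2
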